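## Structural features

Atom labels follow the benzofuran numbering of the target 17 throughout, also in its precursors. The target is a 3,3a-dihydrobenzofuran-6(2H)-one: a tetrahydrofuran ring (ring A: O1, C2, C3, C3a, C7a) fused along C3a–C7a to a six-membered cross-conjugated dienone (ring B: C3a, C4 to C7, C7a). Ring B holds a 2-methoxy enone (C4=C5(OMe)–C6=O) and, on the other side of the carbonyl, a vinylogous ester (C6(=O)–C7=C7a–O1) that links it to ring A. Three stereocentres are contiguous: C2 (R, 3,4,5-trimethoxyphenyl), C3 (S, methyl) and the quaternary ring-fusion carbon C3a (S, allyl). Aryl and methyl are cis, methyl and allyl trans. The fragile parts are the 4,4-disubstituted cyclohexadienone (its allyl group can migrate by [3,3] shifts on heating, and acid leads to aromatisation), the two enol ethers, the ionisable electron-rich benzylic C2–O1 bond and the terminal alkene. The real difficulty is the all-carbon quaternary centre C3a next to C3, which has to be made without ring B ever becoming aromatic and with the right oxygenation at C5 and C6. The key step uses the fact that C5 carries a methoxy group next to the C6 carbonyl. C5 can therefore be a sulfonyl-stabilised carbanion whose sulfonyl group later leaves to give the C4=C5 enol ether, while C6–C7=C7a–O1 is already present as an exocyclic β-alkoxyacrylate on ring A.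

## Logic of the disconnections

17 ⇒ 16. The C4=C5 double bond is taken back to a C5 carbon carrying methoxy and phenylsulfonyl. This puts a carbanion-stabilising group on C5, which is what makes the next cut possible. The forward step must expel sulfinate towards C4 under conditions mild enough to leave the allyl group on C3a.

16 ⇒ 15. The C5–C6 bond of ring B is cut. Ring B disappears and a monocyclic ring A remains that already carries all three stereocentres, the ester carbon C6 on an exocyclic C7=C7a bond and C5 on a two-carbon arm. The forward step requires that C5 is the only site deprotonated and that the ester sits cis to C3a (E geometry), since only then can C5 reach C6.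

15 ⇒ 14. The C5–S bond is cut back to a dimethyl acetal. The sulfone would not survive enolate chemistry, hydride reduction or methanolic palladium chemistry, so it is introduced last. The forward exchange must use an acid weak enough to spare the enol ether and its geometry.

14 ⇒ 13. The O1–C7a and C7–C6 bonds are cut together, which leads back to an alkynol, carbon monoxide and methanol. The reason is stereochemical: anti addition of oxygen and palladium across the alkyne, followed by carbonylation with retention, puts the ester trans to O1, which is the E geometry needed by 15. A carbonyl olefination of a lactone would leave that geometry to thermodynamics. The demand on the forward step is that the vinylpalladium intermediate takes up CO faster than it reacts with the allyl group.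

13 ⇒ 12 ⇒ 11. C7 is removed (one-carbon alkyne homologation of a masked aldehyde), and the lactol is taken back to the lactone. This returns to a γ-lactone in which C3a is the α-carbon, so the quaternary centre can be built by enolate alkylation. The forward homologation has to work on an aldehyde that is held in its closed form and flanked by a quaternary carbon.

11 ⇒ 10 + 7. The C3a–allyl bond is cut. The enolate of 10 has the C3 methyl and the C2 aryl group on the same face, so the second electrophile must enter trans to methyl. This fixes the order: the arm that becomes C4–C5 goes in first, the allyl group last.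

10 ⇒ 9 ⇒ 8 ⇒ 6 + 7. The acetal is taken back to an aldehyde and this to a terminal alkene, and the C3a–C4 bond is cut as a first allylation. One reagent, 7, thus supplies both arms. The forward oxidative cleavage must spare the electron-rich arene.

6 ⇒ 5 ⇒ 4 ⇒ 3. The lactone is taken back to a 1,4-diol and the primary hydroxyl to a terminal alkene. This leaves an acyclic homoallylic alcohol with the two stereocentres C2 and C3 in a syn relationship, which corresponds to the cis lactone.

3 ⇒ 1 + 2. The C2–C3 bond is cut as a crotylation of an aryl aldehyde. The Z geometry of 2 gives the syn relationship and a chiral Brønsted acid gives the absolute configuration. The forward step must deliver high enantiomeric purity, because every later stereocentre is relayed from these two.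

## Other disconnections considered

Alternative 1: The cut is C2–C3 of ring A, made while ring B is still aromatic. In the forward direction the diazoalkane A1 is decomposed by the Rh2(PTAD)4 enantiomer that delivers the (2R,3S) product. The carbene at the future C3 inserts into the benzylic C–H bond of the neighbouring 3,4,5-trimethoxybenzyl ether and closes ring A as the cis-dihydrobenzofuran A2. Heating A2 would then move the allyl group from O6 to C3a by a Claisen shift followed by a Cope shift (C7 is blocked by bromine, C5 by methoxy) to give the bromodienone A3, and reductive removal of bromine would give 17. In its favour, one catalytic asymmetric event sets C2 and C3 cis with catalyst control, and insertions of this type are established chemistry. On precedent for the key step this alternative is the better of the two. Against it here: a pentasubstituted arene with the bromine in a defined position has to be prepared, and the quaternary centre is left to a thermal sigmatropic cascade at the very end. The facial preference at C3a would rest on the adjacent methyl group alone. The cascade is reversible, so A3 would be one of several allyl isomers that can interconvert at the temperature needed. The last step must remove a vinylic bromine without touching the allyl group or the dienone. The chosen plan sets C3a by a kinetically controlled enolate alkylation at low temperature and never makes ring B aromatic, so no such equilibrium arises. Step economy is expected to be about equal. Mechanistically the alternative has a secure key step and an uncertain endgame, whereas the chosen plan has two unprecedented late steps, each with a fallback in known chemistry.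

Alternative 2: The cut is C3a–C7a. In the forward direction the cyclobutenone A4 is heated. The four-membered ring opens, and the ketene carbon of the opened form bonds to the disubstituted alkene terminus in a six-electron electrocyclisation, giving the 6,6-disubstituted cyclohexa-2,4-dienone A5. Desilylation, addition of the freed hydroxyl to the ring carbonyl and loss of isopropanol with carbonyl transposition would then give 17. In its favour, the plan is convergent, the four-carbon unit brings all the oxygen atoms of ring B in the right places, and the quaternary carbon forms under neutral thermal conditions in a well-known type of ring expansion. On convergence and on precedent of the key step it is the equal or the better of the chosen plan, and its longest linear sequence could be shorter. Against it here: the configuration at C3a is decided by the alkene geometry in A4 and by the helical sense of the closure, and only the acyclic stereocentre C3 on a freely rotating chain can bias the latter, so poor induction is to be expected. A4 also needs a trisubstituted alkene of defined geometry whose two sp3 substituents (allyl and the branched chain) are hard to tell apart in any olefination. A5 is a linearly conjugated dienone with an allyl group on the saturated carbon and is open to dimerisation and [3,3] shifts. The chosen plan controls C3a by structure, since both ring substituents shield one face of a cyclic enolate; on stereocontrol it is the better, on mechanism of the key step the less secure.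

Alternative 3: The cuts are C3a–C4 and C7–C7a, both made on the lactone 6 of the chosen route. In the forward direction the enolate of 6 adds to the enone A6 (Michael addition, C3a–C4). After proton transfer the methyl ketone enolate attacks the lactone carbonyl (Claisen condensation, C7–C7a), and O1 closes again onto the resulting 1,3-dicarbonyl unit to give A7. Oxidation to the phenol A8 and an allylation with dearomatisation at C3a would complete the synthesis. In its favour, ring B is made from 6 in one operation with enolate chemistry only. On step count to the bicyclic skeleton it is clearly better than the chosen plan, and the source of C2 and C3 is the same in both, so they are equal there. Against it here: A6 is a donor-substituted acceptor prone to polymerisation, and the sequence needs a proton transfer between two condensations on a hindered lactone. More seriously, the allyl group is missing. The C3a stereocentre formed in the Michael step is erased in A8, and the quaternary centre must then be created on a phenol in competition with O-allylation and attack at C7, with only the C3 methyl group to direct the face. The hardest feature of the target is thus left to the final step. The chosen plan installs both substituents of C3a on the lactone before ring B exists. The alternative is shorter up to A7, but its endgame is less controlled than steps 11 and 12 with their fallbacks.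

Key step: step 11

Assumption: the (R)-configured phosphoric acid of step 1 is taken to direct the crotyl group to the re face of 1. If the sense is the reverse, the (S)-acid is used and nothing else in the route changes.

## Route

Step 1
Reactants: 1 3,4,5-trimethoxybenzaldehyde; 2 (Z)-2-(but-2-en-1-yl)-4,4,5,5-tetramethyl-1,3,2-dioxaborolane ((Z)-crotylboronic acid pinacol ester)
Product: 3 (1R,2S)-2-methyl-1-(3,4,5-trimethoxyphenyl)but-3-en-1-ol
Conditions: (R)-3,3'-bis(2,4,6-triisopropylphenyl)-1,1'-binaphthyl-2,2'-diyl hydrogen phosphate (5 mol%), 4 Å molecular sieves, toluene, −30 °C; aqueous work-up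
Reagents that add atoms: none
Why: Chiral phosphoric acid-catalysed crotylboration through a closed chair (Zimmerman–Traxler) transition state: the Z geometry of 2 places the methyl group axial and gives the syn (1R,2S) relationship, while the (R)-acid, hydrogen-bonded to a boronate oxygen and to the formyl hydrogen, selects the re face of 1 and sets C1 as R.

Step 2
Reactants: 3 (1R,2S)-2-methyl-1-(3,4,5-trimethoxyphenyl)but-3-en-1-ol
Product: 4 (1R,2S)-2-methyl-1-(3,4,5-trimethoxyphenyl)butane-1,4-diol
Conditions: 9-borabicyclo[3.3.1]nonane (9-BBN, 2.2 equiv), THF, 0 °C to rt; then NaOH, H2O2, 0 °C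
Reagents that add atoms: hydrogen peroxide, OO
Why: Anti-Markovnikov hydroboration–oxidation; the bulky borane puts boron on the terminal carbon, one equivalent is consumed by the free hydroxyl, and neither stereocentre is touched.

Step 3
Reactants: 4 (1R,2S)-2-methyl-1-(3,4,5-trimethoxyphenyl)butane-1,4-diol
Product: 6 (4S,5R)-4-methyl-5-(3,4,5-trimethoxyphenyl)dihydrofuran-2(3H)-one, via lactol 5 (not isolated)
Conditions: TEMPO (20 mol%), PhI(OAc)2 (2.5 equiv), CH2Cl2, rt
Reagents that add atoms: none
Why: Nitroxyl-catalysed oxidative lactonisation of a 1,4-diol: the unhindered primary alcohol is oxidised first, the secondary hydroxyl closes onto the new carbonyl to give lactol 5, and 5 is oxidised again; no stereocentre is α to the carbonyl that forms, so the cis relationship is kept.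

Step 4
Reactants: 6 (4S,5R)-4-methyl-5-(3,4,5-trimethoxyphenyl)dihydrofuran-2(3H)-one; 7 allyl bromide
Product: 8 (3S,4S,5R)-3-allyl-4-methyl-5-(3,4,5-trimethoxyphenyl)dihydrofuran-2(3H)-one
Conditions: LiN(iPr)2 (1.05 equiv), THF, −78 °C; then 7 (1.1 equiv), −78 °C
Reagents that add atoms: none
Why: Lithium enolate alkylation of a γ-butyrolactone; the allyl group enters trans to the neighbouring methyl group, but this centre is enolised again in step 6, so its configuration is not critical.

Step 5
Reactants: 8 (3S,4S,5R)-3-allyl-4-methyl-5-(3,4,5-trimethoxyphenyl)dihydrofuran-2(3H)-one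
Product: 10 (3S,4S,5R)-3-(2,2-dimethoxyethyl)-4-methyl-5-(3,4,5-trimethoxyphenyl)dihydrofuran-2(3H)-one, via aldehyde 9 (not isolated)
Conditions: O3, CH2Cl2–MeOH (3:1), Sudan red 7B as indicator, −78 °C; Me2S, −78 °C to rt; then TsOH·H2O (5 mol%), rt
Reagents that add atoms: methanol, CO; ozone, [O-][O+]=O (supplies the carbonyl oxygen of 9 only)
Why: Ozonolysis of the terminal alkene with reductive work-up gives aldehyde 9, which is acetalised in the same pot by acid catalysis in methanol; the alkene reacts with ozone faster than the trimethoxyarene, and the indicator marks the end point.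

Step 6
Reactants: 10 (3S,4S,5R)-3-(2,2-dimethoxyethyl)-4-methyl-5-(3,4,5-trimethoxyphenyl)dihydrofuran-2(3H)-one; 7 allyl bromide
Product: 11 (3R,4S,5R)-3-allyl-3-(2,2-dimethoxyethyl)-4-methyl-5-(3,4,5-trimethoxyphenyl)dihydrofuran-2(3H)-one
Conditions: LiN(iPr)2 (1.2 equiv), THF, −78 °C; DMPU, 7 (2 equiv), −78 to −40 °C
Reagents that add atoms: none
Why: Alkylation of a trisubstituted lactone enolate: the methyl and aryl groups lie on the same face of the planar enolate, so allyl bromide attacks from the opposite face and the allyl group ends up trans to methyl; this sets the quaternary centre (C3a of 17) and fixes which arm is cis to methyl.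

Step 7
Reactants: 11 (3R,4S,5R)-3-allyl-3-(2,2-dimethoxyethyl)-4-methyl-5-(3,4,5-trimethoxyphenyl)dihydrofuran-2(3H)-one
Product: 12 (3R,4S,5R)-3-allyl-3-(2,2-dimethoxyethyl)-4-methyl-5-(3,4,5-trimethoxyphenyl)tetrahydrofuran-2-ol (anomer mixture)
Conditions: iBu2AlH (1.2 equiv), CH2Cl2, −78 °C; aqueous potassium sodium tartrate
Reagents that add atoms: none
Why: Partial reduction of a lactone to the lactol; the tetrahedral aluminium alkoxide survives at low temperature until work-up, and the acetal and the alkene are inert.

Step 8
Reactants: 12 (3R,4S,5R)-3-allyl-3-(2,2-dimethoxyethyl)-4-methyl-5-(3,4,5-trimethoxyphenyl)tetrahydrofuran-2-ol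
Product: 13 (1R,2S,3R)-3-(2,2-dimethoxyethyl)-3-ethynyl-2-methyl-1-(3,4,5-trimethoxyphenyl)hex-5-en-1-ol
Conditions: dimethyl (1-diazo-2-oxopropyl)phosphonate (2 equiv), K2CO3 (3 equiv), MeOH, 0 °C to rt
Reagents that add atoms: dimethyl (1-diazo-2-oxopropyl)phosphonate, CC(=O)C(=[N+]=[N-])P(=O)(OC)OC
Why: Seyferth–Gilbert homologation with the Ohira–Bestmann reagent: the open hydroxy aldehyde form of 12 reacts with the diazophosphonate anion, and the alkylidene carbene formed by loss of phosphate and N2 undergoes a 1,2-hydrogen shift to the terminal alkyne; the carbon next to the aldehyde is quaternary and cannot epimerise.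

Step 9
Reactants: 13 (1R,2S,3R)-3-(2,2-dimethoxyethyl)-3-ethynyl-2-methyl-1-(3,4,5-trimethoxyphenyl)hex-5-en-1-ol
Product: 14 methyl (E)-2-[(3R,4S,5R)-3-allyl-3-(2,2-dimethoxyethyl)-4-methyl-5-(3,4,5-trimethoxyphenyl)dihydrofuran-2(3H)-ylidene]acetate
Conditions: PdCl2(MeCN)2 (5 mol%), p-benzoquinone (1.5 equiv), CO (1 atm), MeOH, 0 °C
Reagents that add atoms: carbon monoxide, [C-]#[O+]; methanol, CO
Why: Oxidative cyclisation–methoxycarbonylation of a 4-yn-1-ol: divalent palladium activates the alkyne, the hydroxyl adds anti in the 5-exo-dig mode to give a vinylpalladium species with the metal trans to O1, and CO insertion and methanolysis with retention place the ester trans to O1 (E, cis to C3a); p-benzoquinone reoxidises zerovalent palladium.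

Step 10
Reactants: 14 methyl (E)-2-[(3R,4S,5R)-3-allyl-3-(2,2-dimethoxyethyl)-4-methyl-5-(3,4,5-trimethoxyphenyl)dihydrofuran-2(3H)-ylidene]acetate
Product: 15 methyl (E)-2-[(3R,4S,5R)-3-allyl-3-[(2R)-2-methoxy-2-(phenylsulfonyl)ethyl]-4-methyl-5-(3,4,5-trimethoxyphenyl)dihydrofuran-2(3H)-ylidene]acetate (one epimer at the sulfone carbon drawn; both are expected and both serve)
Conditions: PhSO2H (2 equiv), CaCl2, CH2Cl2, 0 °C to rt
Reagents that add atoms: benzenesulfinic acid, O=S(O)c1ccccc1
Why: Acid-mediated exchange of one methoxy group of a dimethyl acetal for sulfinate through the oxocarbenium ion, a known preparation of α-alkoxy sulfones; CaCl2 binds the methanol released, and the weak acid in a non-aqueous medium should leave the electron-poor enol ether and its E geometry untouched.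

Step 11
Reactants: 15 methyl (E)-2-[(3R,4S,5R)-3-allyl-3-[(2R)-2-methoxy-2-(phenylsulfonyl)ethyl]-4-methyl-5-(3,4,5-trimethoxyphenyl)dihydrofuran-2(3H)-ylidene]acetate
Product: 16 (2R,3S,3aR,5S)-3a-allyl-5-methoxy-3-methyl-5-(phenylsulfonyl)-2-(3,4,5-trimethoxyphenyl)-3,3a,4,5-tetrahydrobenzofuran-6(2H)-one (one C5 epimer drawn)
Conditions: LiN(iPr)2 (1.15 equiv), THF, −78 to −30 °C; AcOH, −78 °C
Reagents that add atoms: none
Why: Proposed new method: LiN(iPr)2 removes the C5 hydrogen, the only activated one in 15 (α to sulfonyl and methoxy; C3a has no hydrogen, so the β-alkoxyacrylate has no γ-position to deprotonate), and the α-methoxy sulfonyl carbanion adds to the ester carbonyl C6; collapse of the tetrahedral intermediate with loss of methoxide forms the C5–C6 bond and the C6 ketone. The closest known reaction type is the acylation of lithiated α-alkoxy sulfones, and of sulfone carbanions in general, by esters between two molecules; its use to close a ring onto a vinylogous carbonate is new. Ring B closes in the 6-exo-trig mode, the C6=O bond being exocyclic to the ring C5–C4–C3a–C7a–C7–C6. The new stereocentre C5 is set only by the approach of the ester to a configurationally labile carbanion held on the face of ring A syn to the C3 methyl group, and either epimer is acceptable because C5 becomes trigonal in step 12. The step needs attack at the carbonyl and not conjugate attack at C7a, which is secured because the latter would form a four-membered ring. It also needs C6 within reach of C5, which is secured by the E geometry fixed in step 9. The product has no hydrogen on C5 and cannot be deprotonated further, so little more than one equivalent of base suffices, and the cold acetic acid quench removes lithium methoxide before it can reopen the ketone or start the elimination of step 12.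

Step 12
Reactants: 16 (2R,3S,3aR,5S)-3a-allyl-5-methoxy-3-methyl-5-(phenylsulfonyl)-2-(3,4,5-trimethoxyphenyl)-3,3a,4,5-tetrahydrobenzofuran-6(2H)-one
Product: 17 (2R,3S,3aS)-3a-allyl-5-methoxy-3-methyl-2-(3,4,5-trimethoxyphenyl)-3,3a-dihydrobenzofuran-6(2H)-one
Conditions: DBU (3 equiv), MeCN, 20 to 50 °C
Reagents that add atoms: none
Why: Proposed new method: DBU removes one of the C4 hydrogens, the only hydrogens β to the sulfonyl group, while benzenesulfinate leaves from C5 in an E2 process with E1 character, helped by the methoxy lone pair and by conjugation of the new C4=C5 bond with the C6 carbonyl; the closest known reaction types are the base-induced loss of sulfinic acid from alkylated α-alkoxy sulfones to give enol ethers and the dehydrosulfonylation of α-sulfonyl carbonyl compounds, but the case with a ketone on the sulfone-bearing carbon is unexplored; no stereocentre is formed or touched, and the temperature stays low enough to keep the allyl group on C3a.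

## Compound list

1 | 3,4,5-trimethoxybenzaldehyde | COc1cc(C=O)cc(OC)c1OC | starting material
2 | (Z)-2-(but-2-en-1-yl)-4,4,5,5-tetramethyl-1,3,2-dioxaborolane | C/C=C\CB1OC(C)(C)C(C)(C)O1 | starting material
3 | (1R,2S)-2-methyl-1-(3,4,5-trimethoxyphenyl)but-3-en-1-ol | C=C[C@H](C)[C@@H](O)c1cc(OC)c(OC)c(OC)c1 | intermediate
4 | (1R,2S)-2-methyl-1-(3,4,5-trimethoxyphenyl)butane-1,4-diol | OCC[C@H](C)[C@@H](O)c1cc(OC)c(OC)c(OC)c1 | intermediate
5 | (4S,5R)-4-methyl-5-(3,4,5-trimethoxyphenyl)tetrahydrofuran-2-ol (anomer mixture, not isolated) | C[C@H]1CC(O)O[C@H]1c1cc(OC)c(OC)c(OC)c1 | intermediate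
6 | (4S,5R)-4-methyl-5-(3,4,5-trimethoxyphenyl)dihydrofuran-2(3H)-one | C[C@H]1CC(=O)O[C@H]1c1cc(OC)c(OC)c(OC)c1 | intermediate
7 | allyl bromide | C=CCBr | starting material
8 | (3S,4S,5R)-3-allyl-4-methyl-5-(3,4,5-trimethoxyphenyl)dihydrofuran-2(3H)-one | C=CC[C@@H]1C(=O)O[C@@H](c2cc(OC)c(OC)c(OC)c2)[C@H]1C | intermediate
9 | 2-[(3S,4S,5R)-4-methyl-2-oxo-5-(3,4,5-trimethoxyphenyl)tetrahydrofuran-3-yl]acetaldehyde (not isolated) | O=CC[C@@H]1C(=O)O[C@@H](c2cc(OC)c(OC)c(OC)c2)[C@H]1C | intermediate
10 | (3S,4S,5R)-3-(2,2-dimethoxyethyl)-4-methyl-5-(3,4,5-trimethoxyphenyl)dihydrofuran-2(3H)-one | COC(OC)C[C@@H]1C(=O)O[C@@H](c2cc(OC)c(OC)c(OC)c2)[C@H]1C | intermediate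
11 | (3R,4S,5R)-3-allyl-3-(2,2-dimethoxyethyl)-4-methyl-5-(3,4,5-trimethoxyphenyl)dihydrofuran-2(3H)-one | C=CC[C@]1(CC(OC)OC)C(=O)O[C@@H](c2cc(OC)c(OC)c(OC)c2)[C@H]1C | intermediate
12 | (3R,4S,5R)-3-allyl-3-(2,2-dimethoxyethyl)-4-methyl-5-(3,4,5-trimethoxyphenyl)tetrahydrofuran-2-ol (anomer mixture) | C=CC[C@]1(CC(OC)OC)C(O)O[C@@H](c2cc(OC)c(OC)c(OC)c2)[C@H]1C | intermediate
13 | (1R,2S,3R)-3-(2,2-dimethoxyethyl)-3-ethynyl-2-methyl-1-(3,4,5-trimethoxyphenyl)hex-5-en-1-ol | C=CC[C@](CC(OC)OC)(C#C)[C@H](C)[C@@H](O)c1cc(OC)c(OC)c(OC)c1 | intermediate
14 | methyl (E)-2-[(3R,4S,5R)-3-allyl-3-(2,2-dimethoxyethyl)-4-methyl-5-(3,4,5-trimethoxyphenyl)dihydrofuran-2(3H)-ylidene]acetate | C=CC[C@]1(CC(OC)OC)/C(=C\C(=O)OC)O[C@@H](c2cc(OC)c(OC)c(OC)c2)[C@H]1C | intermediate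
15 | methyl (E)-2-[(3R,4S,5R)-3-allyl-3-[(2R)-2-methoxy-2-(phenylsulfonyl)ethyl]-4-methyl-5-(3,4,5-trimethoxyphenyl)dihydrofuran-2(3H)-ylidene]acetate (one epimer at the sulfone carbon drawn) | C=CC[C@]1(C[C@H](OC)S(=O)(=O)c2ccccc2)/C(=C\C(=O)OC)O[C@@H](c2cc(OC)c(OC)c(OC)c2)[C@H]1C | intermediate
16 | (2R,3S,3aR,5S)-3a-allyl-5-methoxy-3-methyl-5-(phenylsulfonyl)-2-(3,4,5-trimethoxyphenyl)-3,3a,4,5-tetrahydrobenzofuran-6(2H)-one (one C5 epimer drawn) | C=CC[C@]12C[C@](OC)(S(=O)(=O)c3ccccc3)C(=O)C=C1O[C@@H](c1cc(OC)c(OC)c(OC)c1)[C@H]2C | intermediate
17 | (2R,3S,3aS)-3a-allyl-5-methoxy-3-methyl-2-(3,4,5-trimethoxyphenyl)-3,3a-dihydrobenzofuran-6(2H)-one | C=CC[C@]12C=C(OC)C(=O)C=C1O[C@@H](c1cc(OC)c(OC)c(OC)c1)[C@H]2C | target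

## Step count and least certain steps

Total: 12 steps. Longest linear sequence: 12 steps (the route is linear; 7 is used twice).

Step 11 (key step). The most likely failure is that the carbanion adds too slowly to the ester carbonyl, which is deactivated by the push–pull conjugation. The carbanion would then decay by loss of sulfinate, or methoxide would reverse the acylation on warming. The fallback keeps the C5–C6 bond but makes it by the known addition of a sulfonyl carbanion to an aldehyde followed by oxidation. It sets out from 14 and returns at 16: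
- Reduction of the ester with iBu2AlH should give the allylic alcohol (E)-2-[(3R,4S,5R)-3-allyl-3-(2,2-dimethoxyethyl)-4-methyl-5-(3,4,5-trimethoxyphenyl)dihydrofuran-2(3H)-ylidene]ethan-1-ol F1.
- MnO2 should oxidise F1 to the aldehyde (E)-2-[(3R,4S,5R)-3-allyl-3-(2,2-dimethoxyethyl)-4-methyl-5-(3,4,5-trimethoxyphenyl)dihydrofuran-2(3H)-ylidene]acetaldehyde F2.
- Exchange with PhSO2H and CaCl2 as in step 10 should give (E)-2-[(3R,4S,5R)-3-allyl-3-[2-methoxy-2-(phenylsulfonyl)ethyl]-4-methyl-5-(3,4,5-trimethoxyphenyl)dihydrofuran-2(3H)-ylidene]acetaldehyde F3.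
- LiN(iPr)2 at −78 °C should close ring B by addition of the C5 carbanion to the aldehyde, giving (2R,3S,3aR)-3a-allyl-5-methoxy-3-methyl-5-(phenylsulfonyl)-2-(3,4,5-trimethoxyphenyl)-2,3,3a,4,5,6-hexahydrobenzofuran-6-ol F4.
- Oxidation of the allylic alcohol F4 with MnO2 (or Dess–Martin periodinane buffered with NaHCO3) then gives 16.

Step 12. The most likely failure is that sulfinate does not leave under mild conditions, because the adjacent carbonyl opposes positive charge at C5, while more forcing conditions start [3,3] migration of the allyl group or cleavage of the α-sulfonyl ketone. The fallback replaces the elimination by a reduction–oxidation pair of known reactions. It sets out from 16 and returns at 17: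
- Reductive desulfonylation with Al(Hg) in aqueous THF should give (2R,3S,3aR)-3a-allyl-5-methoxy-3-methyl-2-(3,4,5-trimethoxyphenyl)-3,3a,4,5-tetrahydrobenzofuran-6(2H)-one F5.
- Enolisation towards C5, the only possible direction, with LiN(iPr)2 and trapping with Me3SiCl should give [(2R,3S,3aR)-3a-allyl-5-methoxy-3-methyl-2-(3,4,5-trimethoxyphenyl)-2,3,3a,4-tetrahydrobenzofuran-6-yl]oxy(trimethyl)silane F6.
- Saegusa–Ito oxidation of F6 with Pd(OAc)2 in MeCN at room temperature introduces the C4=C5 bond and gives 17.

Step 9. The most likely failure is that the vinylpalladium intermediate, which lies cis to C3a, inserts the neighbouring allyl alkene before it takes up CO, or that the divalent palladium/benzoquinone system attacks the terminal alkene in a Wacker-type reaction. The fallback builds the enol ether from the lactone without a vinyl–metal species. It sets out from 11 and returns at 14: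
- Addition of LiCH2CO2Me (from methyl acetate and LiN(iPr)2, THF, −78 °C) to the lactone carbonyl should give methyl 2-[(3R,4S,5R)-3-allyl-3-(2,2-dimethoxyethyl)-2-hydroxy-4-methyl-5-(3,4,5-trimethoxyphenyl)tetrahydrofuran-2-yl]acetate F7.
- Dehydration with (CF3CO)2O and pyridine, then Et3N, can only go to the exocyclic position and is expected to give mainly the isomer with the ester away from the quaternary carbon, methyl (Z)-2-[(3R,4S,5R)-3-allyl-3-(2,2-dimethoxyethyl)-4-methyl-5-(3,4,5-trimethoxyphenyl)dihydrofuran-2(3H)-ylidene]acetate F8.
- Photochemical E/Z isomerisation of the β-alkoxyacrylate (300 nm, acetone as sensitiser) establishes a mixture from which 14 is separated, and F8 is recycled.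

Step 8. The most likely failure is slow reaction of the diazophosphonate anion, because the lactol stays closed and the aldehyde carbon is flanked by a quaternary centre, so the reagent decomposes first. The fallback uses a more reactive, unstabilised ylide and a separate elimination. It sets out from 12 and returns at 13:
- A Wittig reaction with the ylide from (bromomethyl)triphenylphosphonium bromide and KOtBu in THF should give (1R,2S,3R)-3-(2-bromovinyl)-3-(2,2-dimethoxyethyl)-2-methyl-1-(3,4,5-trimethoxyphenyl)hex-5-en-1-ol F9.
- Dehydrobromination of F9 with excess KOtBu then gives 13.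

Step 10. The most likely failures are an incomplete exchange (an equilibrium that lies on the acetal side), loss of methanol from the acetal to an enol ether arm, or slow acid-promoted drift of the E geometry. The fallback introduces sulfur as a thiolate equivalent at low temperature and oxidises afterwards. It sets out from 14 and returns at 15:
- PhSSiMe3 with catalytic Me3SiOSO2CF3 in CH2Cl2 at −78 °C should give the mixed O,S-acetal methyl (E)-2-[(3R,4S,5R)-3-allyl-3-[2-methoxy-2-(phenylsulfanyl)ethyl]-4-methyl-5-(3,4,5-trimethoxyphenyl)dihydrofuran-2(3H)-ylidene]acetate F10.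
- Oxidation of F10 at sulfur with H2O2 and catalytic (NH4)6Mo7O24 in ethanol at 0 °C is much faster than oxidation of the terminal alkene or the electron-poor enol ether and gives 15.

## Further compounds

F1 | step 11 | (E)-2-[(3R,4S,5R)-3-allyl-3-(2,2-dimethoxyethyl)-4-methyl-5-(3,4,5-trimethoxyphenyl)dihydrofuran-2(3H)-ylidene]ethan-1-ol | C=CC[C@]1(CC(OC)OC)/C(=C\CO)O[C@@H](c2cc(OC)c(OC)c(OC)c2)[C@H]1C
F2 | step 11 | (E)-2-[(3R,4S,5R)-3-allyl-3-(2,2-dimethoxyethyl)-4-methyl-5-(3,4,5-trimethoxyphenyl)dihydrofuran-2(3H)-ylidene]acetaldehyde | C=CC[C@]1(CC(OC)OC)/C(=C\C=O)O[C@@H](c2cc(OC)c(OC)c(OC)c2)[C@H]1C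
F3 | step 11 | (E)-2-[(3R,4S,5R)-3-allyl-3-[2-methoxy-2-(phenylsulfonyl)ethyl]-4-methyl-5-(3,4,5-trimethoxyphenyl)dihydrofuran-2(3H)-ylidene]acetaldehyde (both epimers at the sulfone carbon) | C=CC[C@]1(CC(OC)S(=O)(=O)c2ccccc2)/C(=C\C=O)O[C@@H](c2cc(OC)c(OC)c(OC)c2)[C@H]1C
F4 | step 11 | (2R,3S,3aR)-3a-allyl-5-methoxy-3-methyl-5-(phenylsulfonyl)-2-(3,4,5-trimethoxyphenyl)-2,3,3a,4,5,6-hexahydrobenzofuran-6-ol (mixture at C5 and C6) | C=CC[C@]12CC(OC)(S(=O)(=O)c3ccccc3)C(O)C=C1O[C@@H](c1cc(OC)c(OC)c(OC)c1)[C@H]2C
F5 | step 12 | (2R,3S,3aR)-3a-allyl-5-methoxy-3-methyl-2-(3,4,5-trimethoxyphenyl)-3,3a,4,5-tetrahydrobenzofuran-6(2H)-one (C5 epimers) | C=CC[C@]12CC(OC)C(=O)C=C1O[C@@H](c1cc(OC)c(OC)c(OC)c1)[C@H]2C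
F6 | step 12 | [(2R,3S,3aR)-3a-allyl-5-methoxy-3-methyl-2-(3,4,5-trimethoxyphenyl)-2,3,3a,4-tetrahydrobenzofuran-6-yl]oxy(trimethyl)silane | C=CC[C@]12CC(OC)=C(O[Si](C)(C)C)C=C1O[C@@H](c1cc(OC)c(OC)c(OC)c1)[C@H]2C
F7 | step 9 | methyl 2-[(3R,4S,5R)-3-allyl-3-(2,2-dimethoxyethyl)-2-hydroxy-4-methyl-5-(3,4,5-trimethoxyphenyl)tetrahydrofuran-2-yl]acetate (anomer mixture) | C=CC[C@]1(CC(OC)OC)C(O)(CC(=O)OC)O[C@@H](c2cc(OC)c(OC)c(OC)c2)[C@H]1C
F8 | step 9 | methyl (Z)-2-[(3R,4S,5R)-3-allyl-3-(2,2-dimethoxyethyl)-4-methyl-5-(3,4,5-trimethoxyphenyl)dihydrofuran-2(3H)-ylidene]acetate | C=CC[C@]1(CC(OC)OC)/C(=C/C(=O)OC)O[C@@H](c2cc(OC)c(OC)c(OC)c2)[C@H]1C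
F9 | step 8 | (1R,2S,3R)-3-(2-bromovinyl)-3-(2,2-dimethoxyethyl)-2-methyl-1-(3,4,5-trimethoxyphenyl)hex-5-en-1-ol (E/Z mixture) | C=CC[C@](CC(OC)OC)(C=CBr)[C@H](C)[C@@H](O)c1cc(OC)c(OC)c(OC)c1
F10 | step 10 | methyl (E)-2-[(3R,4S,5R)-3-allyl-3-[2-methoxy-2-(phenylsulfanyl)ethyl]-4-methyl-5-(3,4,5-trimethoxyphenyl)dihydrofuran-2(3H)-ylidene]acetate (both epimers at the sulfur-bearing carbon) | C=CC[C@]1(CC(OC)Sc2ccccc2)/C(=C\C(=O)OC)O[C@@H](c2cc(OC)c(OC)c(OC)c2)[C@H]1C
A1 | alternative 1 | 1-(allyloxy)-2-bromo-4-(1-diazoethyl)-6-methoxy-3-[(3,4,5-trimethoxybenzyl)oxy]benzene | C=CCOc1c(Br)c(OCc2cc(OC)c(OC)c(OC)c2)c(C(C)=[N+]=[N-])cc1OC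
A2 | alternative 1 | (2R,3S)-6-(allyloxy)-7-bromo-5-methoxy-3-methyl-2-(3,4,5-trimethoxyphenyl)-2,3-dihydrobenzofuran | C=CCOc1c(Br)c2O[C@@H](c3cc(OC)c(OC)c(OC)c3)[C@@H](C)c2cc1OC
A3 | alternative 1 | (2R,3S,3aS)-3a-allyl-7-bromo-5-methoxy-3-methyl-2-(3,4,5-trimethoxyphenyl)-3,3a-dihydrobenzofuran-6(2H)-one | C=CC[C@]12C=C(OC)C(=O)C(Br)=C1O[C@@H](c1cc(OC)c(OC)c(OC)c1)[C@H]2C
A4 | alternative 2 | 4-[(3S,4R)-2-allyl-4-(tert-butyldimethylsilyloxy)-3-methyl-4-(3,4,5-trimethoxyphenyl)but-1-en-1-yl]-3-isopropoxy-4-methoxycyclobut-2-en-1-one (alkene geometry and ring C4 configuration left open) | C=CCC(=CC1(OC)C(OC(C)C)=CC1=O)[C@H](C)[C@@H](O[Si](C)(C)C(C)(C)C)c1cc(OC)c(OC)c(OC)c1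
A5 | alternative 2 | (S)-6-allyl-6-[(1R,2S)-1-(tert-butyldimethylsilyloxy)-1-(3,4,5-trimethoxyphenyl)propan-2-yl]-3-isopropoxy-4-methoxycyclohexa-2,4-dien-1-one | C=CC[C@@]1(C=C(OC)C(OC(C)C)=CC1=O)[C@H](C)[C@@H](O[Si](C)(C)C(C)(C)C)c1cc(OC)c(OC)c(OC)c1
A6 | alternative 3 | 3-methoxybut-3-en-2-one | CC(=O)C(=C)OC
A7 | alternative 3 | (2R,3S,3aS,5S)-5-methoxy-3-methyl-2-(3,4,5-trimethoxyphenyl)-3,3a,4,5-tetrahydrobenzofuran-6(2H)-one (one C3a and C5 epimer drawn) | CO[C@H]1C[C@@H]2C(=CC1=O)O[C@@H](c1cc(OC)c(OC)c(OC)c1)[C@H]2C
A8 | alternative 3 | (2R,3S)-5-methoxy-3-methyl-2-(3,4,5-trimethoxyphenyl)-2,3-dihydrobenzofuran-6-ol | COc1cc2c(cc1O)O[C@@H](c1cc(OC)c(OC)c(OC)c1)[C@H]2C
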